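(The readings come from a simulation for substances that don't exist; noise was put on by code.)

Start from a small charge of first nucleophile, 0.900 equiv: it has to last as long as the substrate does, so watch b, its level as a fraction of its own charge.

| flask | substrate | first nucleophile | second nucleophile | remark | time |
|---|---|---|---|---|---|
| elm | 0.20 M | 0.90 equiv | 1.3 equiv | run made earlier |  |
| alder | 0.20 M | 1.8 equiv | 1.3 equiv | run made earlier |  |
| grey | 0.20 M | 0.900 equiv (in portions, 2, over 2.5 min) | 1.30 equiv | first portion at the start, last at 2.5 min | 4.0 min |
| amber | 0.20 M | 0.900 equiv | 1.30 equiv | everything together at the start | 4.0 min |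
| violet | 0.20 M | 0.900 equiv (fed, over 2.5 min) | 1.30 equiv | all else is in the flask from the start; the feed brings no volume worth counting | 4.0 min |
| green | 0.20 M (fed, over 2.5 min) | 0.900 equiv | 1.30 equiv | all else is in the flask from the start; the feed brings no volume worth counting | 4.0 min |
| blue | 0.20 M | 0.900 equiv (fed, over 40 s) | 1.30 equiv | all else is in the flask from the start; the feed brings no volume worth counting | 4.0 min |
- elm (time / min: target / %, substrate / %): 0.250: 2.5, 88.3; 0.833: 6.6, 67.8; 1.33: 8.0, 52.6; 2.00: 9.0, 38.6; 3.00: 8.9, 24.7; 4.00: 8.3, 15.7
- alder (time / s: target / %, substrate / %): 10.0: 2.6, 93.1; 15.0: 4.4, 88.9; 25.0: 4.2, 83.1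

(each reading ± 0.5 percentage points)
- in percentages every species weighs as the substrate in it: one side product counts as two
- steps under discussion: substrate -> intermediate; first nucleophile + intermediate -> target; second nucleophile + intermediate -> other capture product; intermediate -> solvolysis product; second nucleophile <-> dormant form; substrate + target -> side product; 2 first nucleophile -> homo dimer
1. which flask leads in amount of target, in percent of the substrate charged ("all alike" within 1.5 percentage points) (grey / amber / violet / green / blue / all alike)
2. how much target is there at the end, in percent of the substrate charged: grey
3. how much target is there at the end, in percent of the substrate charged: amber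
4. how much target is there at the end, in percent of the substrate charged: violet
5. how much target is there at the end, in percent of the substrate charged: green
6. how much target is there at the end, in percent of the substrate charged: blue

Take the main step first, substrate to intermediate. Elm gives a first-order decay:

k = 0.462 min⁻¹, so the substrate half-life is 1.50 min.

Alder, with twice the first nucleophile, shows 88.9% of substrate at 15.0 s, against 88.3% in elm at 0.250 min. Treat this step as the rate-limiting step, then, and as blind to b.

Now add the fork: each intermediate is caught by the first nucleophile or lost. Take target gained per minute, per substrate standing, as roughly proportional to b, an approximation. Elm gives this over two windows: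

early: 0.0901 min⁻¹
late: 0.0327 min⁻¹
ratio: 2.75

Last, add the self-loss to homo dimer. This step is second order, so by itself it makes b fall as h/(h + t), where h is the self-loss time, the first half-life of a full charge by this step. Put the two window midpoints, 0.541 min and 1.67 min, into that law:

h = 0.0995 min

This is a rough reading, since the late gain is 1 percentage point between readings of scatter 0.5 points.

Under a steady feed over time T, inflow balances self-loss at the standing level s = sqrt(h/T). After the feed ends, b = s·h/(h + s·t), with t counted from that end.

violet: s = 19.9%
all at the start, when half the substrate has gone: b = 6.22%
blue at that moment: b = 9.11%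

My reckoning: expect violet to stand above amber and blue, its level being higher, and blue to stand above amber. Expect amber to repeat elm's 8.3%.

The forecast differs. It names amber, with 7% for grey, 8.3% for amber, 6.7% for violet, 5.2% for green and 8.1% for blue, holding that “Slow feeding reduces dimer loss but lowers the nucleophile level while most substrate ionises, so it doesn't pay”.

The flasks give 12.0% for grey, 9.20% for amber, 16.8% for violet, 4.26% for green and 13.6% for blue, so violet leads.

    substrate → intermediate (k = 0.00760 s⁻¹)
    first nucleophile + intermediate → target (k = 0.610 M⁻¹ s⁻¹)
    second nucleophile + intermediate → other capture product (k = 0.0280 M⁻¹ s⁻¹)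
    intermediate → solvolysis product (k = 0.0460 s⁻¹)
    second nucleophile ⇌ dormant form (K = 1.80, k = 0.00630 s⁻¹)
    substrate + target → side product (k = 0.0170 M⁻¹ s⁻¹)
    2 first nucleophile → homo dimer (k = 0.380 M⁻¹ s⁻¹)

Violet's first nucleophile stands at 4.69% of its charge at 4.00 min, and the law from h gives 4.98%. In green, where all of it stands from the start, the law gives 9.08% at 0.996 min, when solvolysis already uses the intermediate 4.1 times as fast as the first nucleophile does, a ratio that reaches 39 at 4.00 min, with target at 4.26%.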